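If the rate follows the partner in plain proportion (order one in partner), that is the zero of my scale. A flask then counts its partner exposure, the charged partner summed over the minutes, and portions matter through that sum.

| flask | substrate | partner | remark | time |
|---|---|---|---|---|
| noon | 2 mM | 1.8 mM (in portions, 2) | run made earlier; portions every 2.0 min |  |
| autumn | 2 mM | 7.2 mM (in portions, 2) | run made earlier; portions every 2.0 min |  |
| dusk | 1 mM | 3.6 mM (in portions, 2) | run made earlier; portions every 2.0 min |  |
| elm | 2.0 mM | 3.60 mM | everything together at the start | 4.0 min |
| birch | 2.0 mM | 3.60 mM (in portions, 2) | the portions of partner follow each other after 2.0 min, the first at the start | 4.0 min |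

| run | time / min | product / % |
|---|---|---|
| noon | 0.250 | 0.2 |
| noon | 0.417 | 1.4 |
| noon | 0.667 | 2.3 |
| noon | 0.833 | 1.9 |
| noon | 1.33 | 2.8 |
| noon | 2.00 | 5.2 |
| noon | 3.00 | 10.3 |
| autumn | 0.167 | 1.9 |
| autumn | 0.500 | 4.5 |
| autumn | 0.833 | 8.4 |
| autumn | 1.33 | 17.8 |
| autumn | 2.00 | 27.7 |
| autumn | 2.50 | 38.4 |
| autumn | 3.00 | 50.0 |
| dusk | 0.250 | 1.4 |
| dusk | 0.833 | 3.8 |
| dusk | 1.33 | 8.1 |
| dusk | 2.50 | 17.9 |
| dusk | 3.00 | 25.9 |

(standard deviation of a reading: 1 percentage point)

* the flask that ends with the higher amount of product, in percent of the substrate charged, or "neither" when 2 percentage points or less lies between them (elm / birch / neither)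
* final product, as a percentage of the substrate charged, in elm
* final product, as a percentage of the substrate charged, in birch

I read a ladder of rates from the top down. Autumn gained 22 percentage points in its minute at 7.2 mM of partner and 27.7% in 2.0 min at 3.60 mM. Noon gained 5.1 points in its minute at 1.8 mM and 5.2% in 2.0 min at 0.900 mM. Going down, each halving of charged partner went with a rate lower by a factor of 1.61, 2.72 and 1.96, readings that scatter around the plain case. Dusk, with half of autumn's substrate, read 25.9% at 7.20 mM·min, and autumn read 27.7% at the same exposure.

So I took one yardstick, the midpoint exposure, meaning the exposure at which autumn's reading stood at 50.0%: 14.4 mM·min. Elm gets 14.4 mM·min, the same figure, so I reckoned 50.0%. Birch gets 10.8 mM·min, which autumn reached at 2.50 min, so I reckoned 38.4%. Elm leads by 12 points, beyond the margin.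

The forecast chose elm, with 48% (42% to 55%) for elm and 36% (30% to 43%) for birch. My figures stand above both. Its ground was: “An order above one favours having all the partner present from the start, so elm should end higher.”

Elm ended at 46.9% and birch at 37.5%, so elm held more.

    substrate + partner + product → 2 product (k = 4910 M⁻² s⁻¹)
    substrate + partner → product (k = 0.429 M⁻¹ s⁻¹)
    crystals ⇌ product, rate k3*(cs3 - [product]) while solid is left; crystals form when [product] > cs3 (solubility = 0.130 mM, k = 2.67 s⁻¹)
    substrate + product ⇌ idle adduct, settled at all times (K = 960 M⁻¹)

In elm, the step helped by product used substrate 1.5 times as fast as the plain step at 2.41 min, and 1.5 times at 4.00 min. Both steps use substrate and partner one for one.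

One more flask, like elm but with 14 mM of partner, gets 56.0 mM·min, or 3.89 midpoints. Counting the part not yet product as falling by the same factor over each midpoint, I reckon 93.2% product there, and that flask gave 94.2%.

The earlier runs and the new flask are simulated with made-up constants; noise was put on by code.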